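**Plan**

1. Cuts, in retrosynthetic order: the allylic C–OOH bond (ene reaction of singlet oxygen on the remote trisubstituted ring alkene of ovatodiolide); the butenolide C=C (sulfoxide elimination) and the exocyclic C=CH2 (olefination with CH2O); the ring bond between the second CH2 out from the lactone β-carbon and the methyl-bearing alkene carbon (B-alkyl Suzuki–Miyaura macrocyclisation); the Cα–Cβ bond of the fused γ-butyrolactone; the carbinol–alkenyl bond (alkenylzinc plus enal); the Cα–Cβ bond of the butenolide (epoxide opening).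
2. Enabling feature: in the fused five-membered lactone the β-carbon is the ring-fusion CH between the O-bearing carbinol carbon and the ring CH2–CH2 unit. The β-carbon and these two carbons can therefore be an allyl unit, and the lactone oxygen on the neighbouring carbon can carry the α-carbon as a phosphonoacetate ester.
3. The lactone then closes by attack of the ester α-carbanion on the inner end of an η3-allylpalladium unit. This leaves a vinyl group (the two future ring CH2 carbons) and a phosphonate (the future exocyclic methylene).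
4. Order of ring formation: α-phenylthio-γ-lactone (masked butenolide), then the α-phosphono-γ-lactone, then the 14-membered carbocycle; the methylene, the butenolide and the hydroperoxide are unmasked last.
5. Stereochemistry: butenolide γ-carbon from L-proline-catalysed α-aminoxylation; lactone carbinol carbon from (+)-MIB-controlled alkenylzinc addition; lactone β-carbon from that carbinol centre (trans) in the key step; hydroperoxide carbon from face-selective attack on the macrocycle.
6. Alkene geometry: one E-alkene comes from geraniol, the other from syn-hydrozirconation.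

Key step: step 13

Remark: singlet oxygen is assumed to attack the remote trisubstituted ring alkene from the outer face of the 14-membered ring, and this face is taken to give the required configuration at the hydroperoxide carbon; the fallback for step 17 sets this centre by reagent control.

**Route**

Step 1
Reactants: 1 geraniol
Product: 2 geranyl tert-butyldiphenylsilyl ether
Conditions: TBDPSCl, imidazole, CH2Cl2, 0 °C to rt
Reagents that add atoms: tert-butyl(chloro)diphenylsilane, CC(C)(C)[Si](Cl)(c1ccccc1)c1ccccc1
Why: Silylation of the primary allylic alcohol gives a group that survives the carbanion steps; no stereocentre is formed.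

Step 2
Reactants: 2 geranyl tert-butyldiphenylsilyl ether
Product: 4 (4E)-6-(tert-butyldiphenylsilyloxy)-4-methylhex-4-enal, via 6,7-epoxide 3 (not isolated)
Conditions: mCPBA (1.0 equiv), CH2Cl2, −20 °C; then H5IO6, THF/H2O, 0 °C
Reagents that add atoms: 3-chloroperoxybenzoic acid, OOC(=O)c1cccc(Cl)c1
Why: Prilezhaev epoxidation should prefer the remote, more electron-rich alkene (the 2,3-alkene is deactivated by the allylic oxygen), and periodic acid cleavage of the epoxide (Malaprade type) gives the aldehyde with the E-alkene intact.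

Step 3
Reactants: 4 (4E)-6-(tert-butyldiphenylsilyloxy)-4-methylhex-4-enal
Product: 7 (2R,4E)-6-(tert-butyldiphenylsilyloxy)-4-methylhex-4-ene-1,2-diol, via α-aminoxy aldehyde 5 (not isolated), via aminoxy alcohol 6 (not isolated)
Conditions: L-proline (20 mol %), PhNO, DMSO, rt; NaBH4, MeOH, 0 °C; then Zn, AcOH, rt
Reagents that add atoms: nitrosobenzene, O=Nc1ccccc1
Why: Proline-catalysed enamine α-aminoxylation sets the R carbinol centre (the acid-directed electrophile approaches one enamine face), followed by carbonyl reduction and reductive N–O cleavage.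

Step 4
Reactants: 7 (2R,4E)-6-(tert-butyldiphenylsilyloxy)-4-methylhex-4-ene-1,2-diol
Product: 9 (2R)-2-[(2E)-4-(tert-butyldiphenylsilyloxy)-2-methylbut-2-en-1-yl]oxirane, via primary tosylate 8 (not isolated)
Conditions: TsCl, Et3N, Bu2SnO (cat.), CH2Cl2, 0 °C; then K2CO3, MeOH, rt
Reagents that add atoms: none
Why: Selective sulfonylation of the primary hydroxyl and Williamson-type closure by the secondary alkoxide give the terminal epoxide with the carbinol configuration retained.

Step 5
Reactants: 10 pent-3-yn-1-ol
Product: 12 (3E)-4-bromopent-3-en-1-ol, via O-zirconated alkenylzirconocene 11 (not isolated)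
Conditions: Cp2Zr(H)Cl (2.5 equiv), THF, rt to 45 °C; then NBS, 0 °C; aqueous work-up
Reagents that add atoms: N-bromosuccinimide, O=C1CCC(=O)N1Br
Why: syn-Hydrozirconation with excess hydride should equilibrate to zirconium on the methyl-bearing alkyne carbon, and brominolysis with retention gives the E alkenyl bromide.

Step 6
Reactants: 12 (3E)-4-bromopent-3-en-1-ol
Product: 13 (2E)-2-bromo-5-iodopent-2-ene
Conditions: I2, PPh3, imidazole, CH2Cl2, 0 °C
Reagents that add atoms: iodine, II
Why: Appel-type iodination of the primary alcohol leaves the alkenyl bromide untouched.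

Step 7
Reactants: 13 (2E)-2-bromo-5-iodopent-2-ene, 14 (phenylsulfanyl)acetic acid
Product: 15 (5E)-6-bromo-2-(phenylsulfanyl)hept-5-enoic acid (racemic)
Conditions: LiN(iPr)2 (2.1 equiv), THF, −78 to 0 °C; 13, HMPA, −78 °C to rt; aq. HCl
Reagents that add atoms: none
Why: SN2 alkylation of the sulfur-stabilised carboxylate dianion with the primary iodide; the new centre is racemic and is erased later.

Step 8
Reactants: 15 (5E)-6-bromo-2-(phenylsulfanyl)hept-5-enoic acid, 9 (2R)-2-[(2E)-4-(tert-butyldiphenylsilyloxy)-2-methylbut-2-en-1-yl]oxirane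
Product: 17 (5R)-3-[(3E)-4-bromopent-3-en-1-yl]-5-[(2E)-4-(tert-butyldiphenylsilyloxy)-2-methylbut-2-en-1-yl]-3-(phenylsulfanyl)oxolan-2-one (both C3 epimers), via γ-hydroxy acid 16 (not isolated)
Conditions: LiN(iPr)2 (2.1 equiv), THF, −78 to 0 °C; 9, 0 °C to rt; aq. HCl; TsOH (cat.), benzene, rt
Reagents that add atoms: none
Why: The α-thio carboxylate dianion opens the terminal epoxide at CH2 (SN2) and acid-catalysed lactonisation follows; the γ-centre comes unchanged from 9 and the sulfur-bearing carbon forms as a mixture that step 16 removes.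

Step 9
Reactants: 17 silyl-protected α-phenylthio lactone
Product: 18 (5R)-3-[(3E)-4-bromopent-3-en-1-yl]-5-[(2E)-4-hydroxy-2-methylbut-2-en-1-yl]-3-(phenylsulfanyl)oxolan-2-one
Conditions: Bu4NF, AcOH, THF, 0 °C to rt
Reagents that add atoms: none
Why: Buffered fluoride desilylation frees the allylic alcohol without opening the lactone.

Step 10
Reactants: 18 allylic alcohol
Product: 19 (2E)-4-[(2R)-4-[(3E)-4-bromopent-3-en-1-yl]-5-oxo-4-(phenylsulfanyl)oxolan-2-yl]-3-methylbut-2-enal
Conditions: MnO2, CH2Cl2, rt
Reagents that add atoms: none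
Why: MnO2 oxidises only the allylic alcohol to the E-enal; the sulfide and alkenyl bromide are inert.

Step 11
Reactants: 19 enal, 20 methyl prop-2-yn-1-yl carbonate
Product: 23 methyl (2E,4R,5E)-4-hydroxy-6-methyl-7-[(2R)-4-[(3E)-4-bromopent-3-en-1-yl]-5-oxo-4-(phenylsulfanyl)oxolan-2-yl]hepta-2,5-dien-1-yl carbonate, via (E)-alkenyl(dicyclohexyl)borane 21 (not isolated), via (E)-alkenyl(ethyl)zinc 22 (not isolated)
Conditions: Cy2BH, toluene, 0 °C to rt; Et2Zn, −78 °C; (+)-MIB (10 mol %), 19, −78 to −10 °C; aq. NH4Cl
Reagents that add atoms: none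
Why: syn-Hydroboration, boron-to-zinc exchange and amino-alcohol-catalysed 1,2-addition of the alkenylzinc to the aldehyde; (+)-MIB should deliver the alkenyl group to the Re face of the enal carbonyl (catalyst control), giving the R doubly allylic carbinol with an E-alkene.

Step 12
Reactants: 23 doubly allylic alcohol, 24 (diethoxyphosphoryl)acetic acid
Product: 25 (diethoxyphosphoryl)acetate ester of 23 (carbinol carbon R)
Conditions: DCC, DMAP (cat.), CH2Cl2, 0 °C to rt
Reagents that add atoms: none
Why: Steglich esterification under near-neutral conditions avoids ionisation of the doubly allylic alcohol; no stereocentre is touched.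

Step 13
Reactants: 25 phosphonoacetate ester bearing the allylic methyl carbonate
Product: 26 diethyl [(4S,5S)-4-ethenyl-2-oxo-5-[(1E)-2-methyl-3-[(2R)-4-[(3E)-4-bromopent-3-en-1-yl]-5-oxo-4-(phenylsulfanyl)oxolan-2-yl]prop-1-en-1-yl]oxolan-3-yl]phosphonate (mixture at the phosphorus-bearing carbon)
Conditions: Pd2(dba)3·CHCl3 (2.5 mol %), PPh3 (20 mol %), THF (5 mM), 40 °C
Reagents that add atoms: none
Why: Proposed new method: zerovalent palladium ionises the primary allylic carbonate to a cationic η3-allyl complex over the three carbons next to the ester-bearing carbinol, releasing CO2 and methoxide; methoxide deprotonates the phosphonoacetate and the stabilised carbanion attacks the inner allyl terminus anti to palladium, which closes the lactone and leaves a vinyl group. The closest known reaction type is the intramolecular Tsuji–Trost alkylation of amide-tethered active-methylene compounds (phosphonoacetamides included) to 3-phosphono-4-vinyl-γ-lactams; here the tether is an ester that must reach its minor s-cis rotamer, hence high dilution and mild heating. The ring closes 5-exo with respect to the allyl unit, which should be preferred over 7-endo attack at the CH2 terminus. The new stereocentre (lactone C4) is controlled by the adjacent carbinol centre: the two diastereomeric allyl complexes interconvert by η3–η1–η3 at the unsubstituted terminus faster than C–C bond formation, and closure should go through the transition state that places the alkenyl chain on C5 and the incipient vinyl group trans, which is also the more stable arrangement. The step needs ionisation of the primary carbonate and not of the secondary doubly allylic ester or the alkenyl bromide; the better leaving group at the less hindered terminus and PPh3-ligated palladium at 40 °C, where insertion into the C–Br bond is slow, should secure this.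

Step 14
Reactants: 26 trans-α-phosphono-β-vinyl lactone
Product: 28 macrocyclic bis-lactone (14-membered carbocycle carrying the trans-fused α-(diethoxyphosphoryl)-γ-butyrolactone and the bridging α-(phenylsulfanyl)-γ-butyrolactone), via B-alkyl-9-BBN borane 27 (not isolated)
Conditions: 9-BBN-H (1.5 equiv), THF, rt; then PdCl2(dppf) (15 mol %), AsPh3, Cs2CO3, DMF/THF/H2O (2 mM, slow addition), 50 °C
Reagents that add atoms: none
Why: 9-BBN should hydroborate only the monosubstituted vinyl group (anti-Markovnikov), and intramolecular B-alkyl Suzuki–Miyaura coupling with the alkenyl bromide closes the 14-membered ring with retention of the E geometry.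

Step 15
Reactants: 28 macrocyclic α-phosphono lactone
Product: 29 macrocyclic α-methylene-γ-butyrolactone still carrying the α-(phenylsulfanyl) lactone
Conditions: K2CO3, 37 % aq. CH2O, THF, 0 °C to rt
Reagents that add atoms: formaldehyde, C=O
Why: Horner–Wadsworth–Emmons olefination of the α-phosphono lactone with formaldehyde installs the exocyclic methylene while the second lactone, having no α-hydrogen, is inert to the base.

Step 16
Reactants: 29 macrocyclic α-methylene lactone sulfide
Product: 31 ovatodiolide, via sulfoxide 30 (not isolated)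
Conditions: NaIO4, MeOH/THF/H2O, 0 °C to rt; then toluene, CaCO3, 100 °C
Reagents that add atoms: none
Why: Periodate oxidises only the sulfide, and thermal syn-elimination of the sulfoxide toward the lactone ring CH2 gives the butenolide under neutral conditions, so its base-labile γ-centre is not exposed to base.

Step 17
Reactants: 31 ovatodiolide
Product: 32 4-methylene-5β-hydroperoxyovatodiolide
Conditions: O2, tetraphenylporphyrin (cat.), visible light, CH2Cl2, −20 °C
Reagents that add atoms: dioxygen, O=O
Why: Schenck ene reaction: singlet oxygen should attack the most electron-rich alkene, bond to its CH carbon and abstract a hydrogen from the methyl group on the more crowded alkene side (cis effect), giving the exocyclic methylene; the new centre is set by attack on the outer face of the macrocycle (substrate control).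

**Compound list**

1 | geraniol | CC(C)=CCC/C(C)=C/CO | starting material
2 | geranyl tert-butyldiphenylsilyl ether | CC(C)=CCC/C(C)=C/CO[Si](c1ccccc1)(c1ccccc1)C(C)(C)C | intermediate
3 | 6,7-epoxide of 2 (racemic at the epoxide) | CC1(C)OC1CC/C(C)=C/CO[Si](c1ccccc1)(c1ccccc1)C(C)(C)C | intermediate
4 | (4E)-6-(tert-butyldiphenylsilyloxy)-4-methylhex-4-enal | O=CCC/C(C)=C/CO[Si](c1ccccc1)(c1ccccc1)C(C)(C)C | intermediate
5 | (2R,4E)-6-(tert-butyldiphenylsilyloxy)-4-methyl-2-(N-phenylaminooxy)hex-4-enal | O=C[C@H](ONc1ccccc1)C/C(C)=C/CO[Si](c1ccccc1)(c1ccccc1)C(C)(C)C | intermediate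
6 | (2R,4E)-6-(tert-butyldiphenylsilyloxy)-4-methyl-2-(N-phenylaminooxy)hex-4-en-1-ol | OC[C@H](ONc1ccccc1)C/C(C)=C/CO[Si](c1ccccc1)(c1ccccc1)C(C)(C)C | intermediate
7 | (2R,4E)-6-(tert-butyldiphenylsilyloxy)-4-methylhex-4-ene-1,2-diol | OC[C@H](O)C/C(C)=C/CO[Si](c1ccccc1)(c1ccccc1)C(C)(C)C | intermediate
8 | primary 4-methylbenzenesulfonate of 7 | Cc1ccc(cc1)S(=O)(=O)OC[C@H](O)C/C(C)=C/CO[Si](c1ccccc1)(c1ccccc1)C(C)(C)C | intermediate
9 | (2R)-2-[(2E)-4-(tert-butyldiphenylsilyloxy)-2-methylbut-2-en-1-yl]oxirane | C1O[C@@H]1C/C(C)=C/CO[Si](c1ccccc1)(c1ccccc1)C(C)(C)C | intermediate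
10 | pent-3-yn-1-ol | CC#CCCO | starting material
11 | O-zirconated (E)-alkenylzirconocene chloride from 10 | C/C(=C\CCO[Zr](Cl)(C1C=CC=C1)C1C=CC=C1)[Zr](Cl)(C1C=CC=C1)C1C=CC=C1 | intermediate
12 | (3E)-4-bromopent-3-en-1-ol | C/C(Br)=C\CCO | intermediate
13 | (2E)-2-bromo-5-iodopent-2-ene | C/C(Br)=C\CCI | intermediate
14 | (phenylsulfanyl)acetic acid | OC(=O)CSc1ccccc1 | starting material
15 | (5E)-6-bromo-2-(phenylsulfanyl)hept-5-enoic acid (racemic) | OC(=O)C(Sc1ccccc1)CC/C=C(\C)Br | intermediate
16 | γ-hydroxy acid from 15 and 9 (carbinol R, both epimers at the sulfur-bearing carbon) | OC(=O)C(Sc1ccccc1)(CC/C=C(\C)Br)C[C@H](O)C/C(C)=C/CO[Si](c1ccccc1)(c1ccccc1)C(C)(C)C | intermediate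
17 | (5R)-3-[(3E)-4-bromopent-3-en-1-yl]-5-[(2E)-4-(tert-butyldiphenylsilyloxy)-2-methylbut-2-en-1-yl]-3-(phenylsulfanyl)oxolan-2-one (both C3 epimers) | O=C1O[C@H](C/C(C)=C/CO[Si](c2ccccc2)(c2ccccc2)C(C)(C)C)CC1(Sc3ccccc3)CC/C=C(\C)Br | intermediate
18 | (5R)-3-[(3E)-4-bromopent-3-en-1-yl]-5-[(2E)-4-hydroxy-2-methylbut-2-en-1-yl]-3-(phenylsulfanyl)oxolan-2-one | O=C1O[C@H](C/C(C)=C/CO)CC1(Sc3ccccc3)CC/C=C(\C)Br | intermediate
19 | (2E)-4-[(2R)-4-[(3E)-4-bromopent-3-en-1-yl]-5-oxo-4-(phenylsulfanyl)oxolan-2-yl]-3-methylbut-2-enal | O=C1O[C@H](C/C(C)=C/C=O)CC1(Sc3ccccc3)CC/C=C(\C)Br | intermediate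
20 | methyl prop-2-yn-1-yl carbonate | C#CCOC(=O)OC | starting material
21 | (E)-[3-(methoxycarbonyloxy)prop-1-en-1-yl]dicyclohexylborane | COC(=O)OC/C=C/B(C1CCCCC1)C1CCCCC1 | intermediate
22 | (E)-[3-(methoxycarbonyloxy)prop-1-en-1-yl](ethyl)zinc | CC[Zn]/C=C/COC(=O)OC | intermediate
23 | methyl (2E,4R,5E)-4-hydroxy-6-methyl-7-[(2R)-4-[(3E)-4-bromopent-3-en-1-yl]-5-oxo-4-(phenylsulfanyl)oxolan-2-yl]hepta-2,5-dien-1-yl carbonate | O=C1O[C@H](C/C(C)=C/[C@H](O)/C=C/COC(=O)OC)CC1(Sc3ccccc3)CC/C=C(\C)Br | intermediate
24 | (diethoxyphosphoryl)acetic acid | OC(=O)CP(=O)(OCC)OCC | starting material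
25 | (diethoxyphosphoryl)acetate of 23 (carbinol carbon R) | O=C1O[C@H](C/C(C)=C/[C@H](OC(=O)CP(=O)(OCC)OCC)/C=C/COC(=O)OC)CC1(Sc3ccccc3)CC/C=C(\C)Br | intermediate
26 | diethyl [(4S,5S)-4-ethenyl-2-oxo-5-(alkenyl)oxolan-3-yl]phosphonate, trans-β-vinyl lactone (full name in step 13) | O=C1O[C@H](C/C(C)=C/[C@@H]2OC(=O)C(P(=O)(OCC)OCC)[C@H]2C=C)CC1(Sc3ccccc3)CC/C=C(\C)Br | intermediate
27 | B-alkyl-9-borabicyclo[3.3.1]nonane from hydroboration of the vinyl group of 26 | O=C1O[C@H](C/C(C)=C/[C@@H]2OC(=O)C(P(=O)(OCC)OCC)[C@H]2CCB4C5CCCC4CCC5)CC1(Sc3ccccc3)CC/C=C(\C)Br | intermediate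
28 | macrocyclic bis-lactone: 14-membered carbocycle with trans-fused α-(diethoxyphosphoryl)-γ-butyrolactone and bridging α-(phenylsulfanyl)-γ-butyrolactone, both ring alkenes E | CCOP(=O)(OCC)C1C(=O)O[C@H]2/C=C(\C)C[C@@H]3CC(Sc4ccccc4)(CC/C=C(\C)CC[C@H]12)C(=O)O3 | intermediate
29 | α-methylene analogue of 28 (phenylsulfanyl lactone retained) | C=C1C(=O)O[C@H]2/C=C(\C)C[C@@H]3CC(Sc4ccccc4)(CC/C=C(\C)CC[C@H]12)C(=O)O3 | intermediate
30 | sulfoxide of 29 | C=C1C(=O)O[C@H]2/C=C(\C)C[C@@H]3CC(S(=O)c4ccccc4)(CC/C=C(\C)CC[C@H]12)C(=O)O3 | intermediate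
31 | ovatodiolide | C=C1C(=O)O[C@H]2/C=C(\C)C[C@@H]3C=C(CC/C=C(\C)CC[C@H]12)C(=O)O3 | intermediate
32 | 4-methylene-5β-hydroperoxyovatodiolide | C=C1C(=O)O[C@H]2/C=C(\C)C[C@@H]3C=C(CC[C@@H](OO)C(=C)CC[C@H]12)C(=O)O3 | target

**Step count**

Total: 17 steps. Longest linear sequence: 14 steps (steps 1–4 and 8–17, from geraniol).

**Steps most likely to fail**

1. Step 13, the step that carries the proposed method. The ester tether must reach its minor s-cis rotamer, so ring closure may be slow; intermolecular alkylation, proton loss from the allyl complex to a diene, attack at the outer allyl terminus, or ionisation of the secondary doubly allylic ester by zerovalent palladium with loss of configuration at the carbinol carbon could then compete. The fallback for step 13 uses known chemistry, sets out from 23 and comes back to the route at 26. Acylation of 23 with acryloyl chloride and iPr2NEt should give the doubly allylic acrylate F1 with the carbinol configuration untouched. Ring-closing metathesis of the doubly allylic acrylate F1 onto its disubstituted alkene, with the second-generation Hoveyda–Grubbs catalyst in toluene at 80 °C, should give the γ-alkenyl butenolide F2 with release of allyl methyl carbonate. Conjugate addition of (CH2=CH)2CuLi with TMSCl at −78 °C, anti to the γ-substituent, should turn the γ-alkenyl butenolide F2 into the trans-β-vinyl lactone F3 that still lacks the phosphonate. Enolisation of the trans-β-vinyl lactone F3 with LiN(iPr)2, O-phosphorylation with ClP(O)(OEt)2 and 1,3-phosphorus migration of the enol phosphate induced by further LiN(iPr)2 should then give 26.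

2. Step 14. Intermolecular coupling may outrun ring closure, the alkylpalladium intermediate may undergo β-hydride elimination or the borane protodeboronation, and hydroboration may not stay confined to the vinyl group. The fallback for step 14 sets out from 26 and comes back to the route at 28. Hydroboration of 26 with 9-BBN-H and oxidation with NaBO3 should give the primary alcohol F4 in place of the borane. Treatment of the primary alcohol F4 with I2, PPh3 and imidazole should give the primary iodide F5 as the ring-closure substrate. A nickel-catalysed reductive cross-electrophile coupling of the alkyl iodide with the alkenyl bromide within the primary iodide F5 (NiBr2·glyme, 4,4'-di-tert-butyl-2,2'-bipyridine, Mn powder, DMA, slow addition) needs no organoboron nucleophile and no base and should close the ring to 28.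

3. Step 17. Hydrogen abstraction may occur from the ring CH2 groups, which would give tertiary hydroperoxides with a shifted ring alkene; the other trisubstituted alkene may react; and oxygen may arrive on the wrong face. The fallback for step 17 sets out from 31 and ends at 32. Shi epoxidation with the L-fructose-derived ketone enantiomer (2KHSO5·KHSO4·K2SO4, K2CO3 buffer, MeCN/dimethoxymethane/H2O, 0 °C) should give, under reagent control, the macrocyclic epoxide F6 with the S,S configuration at the remote ring alkene. Homolytic opening of the macrocyclic epoxide F6 with Cp2TiCl (trivalent titanium, from Cp2TiCl2 and Mn powder, THF), with loss of a methyl hydrogen, should give the allylic alcohol F7 with the exocyclic methylene and an S carbinol centre. MsCl and Et3N at −40 °C should convert the allylic alcohol F7 into the allylic mesylate F8 without touching the lactones. SN2 displacement on the allylic mesylate F8 by anhydrous H2O2 in Et2O, with inversion, should give 32.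

Further compounds
F1 | step 13 | doubly allylic acrylate | O=C1O[C@H](C/C(C)=C/[C@H](OC(=O)C=C)/C=C/COC(=O)OC)CC1(Sc3ccccc3)CC/C=C(\C)Br
F2 | step 13 | γ-alkenyl butenolide | O=C1O[C@H](C/C(C)=C/[C@@H]2OC(=O)C=C2)CC1(Sc3ccccc3)CC/C=C(\C)Br
F3 | step 13 | trans-β-vinyl lactone | O=C1O[C@H](C/C(C)=C/[C@@H]2OC(=O)C[C@H]2C=C)CC1(Sc3ccccc3)CC/C=C(\C)Br
F4 | step 14 | primary alcohol | O=C1O[C@H](C/C(C)=C/[C@@H]2OC(=O)C(P(=O)(OCC)OCC)[C@H]2CCO)CC1(Sc3ccccc3)CC/C=C(\C)Br
F5 | step 14 | primary iodide | O=C1O[C@H](C/C(C)=C/[C@@H]2OC(=O)C(P(=O)(OCC)OCC)[C@H]2CCI)CC1(Sc3ccccc3)CC/C=C(\C)Br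
F6 | step 17 | macrocyclic epoxide | C=C1C(=O)O[C@H]2/C=C(\C)C[C@@H]3C=C(CC[C@@H]4O[C@@]4(C)CC[C@H]12)C(=O)O3
F7 | step 17 | allylic alcohol | C=C1C(=O)O[C@H]2/C=C(\C)C[C@@H]3C=C(CC[C@H](O)C(=C)CC[C@H]12)C(=O)O3
F8 | step 17 | allylic mesylate | C=C1C(=O)O[C@H]2/C=C(\C)C[C@@H]3C=C(CC[C@H](OS(C)(=O)=O)C(=C)CC[C@H]12)C(=O)O3
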